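**Retrosynthetic overview**
1. Ring D is closed last: C13–C16 by a 5-exo Heck reaction of an 8-(2-bromoacryloyl) lactone, then exo-face hydrogenation sets C16 and saturates C11–C12.
2. C8–C15 comes from C-acylation of the δ-lactone enolate; the Δ12 alkene the Heck step needs comes from SE2′ protodesilylation of a C12 allylsilane.
3. Key step: one radical cascade closes the THF acetal (C5–C6) and the spiro δ-lactone (C9–C10) while desymmetrising a Birch-derived 4-silylcyclohexa-2,5-diene ester.
4. Ring C comes from an arene (1,4-dibromobenzene → 4-TMS-benzoic acid → Birch diene); ring A comes from an asymmetric conjugate methylation that sets C4; the two are joined by a Mitsunobu esterification.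
5. Ring order: A (carbocycle bought, C4 set) → C (dearomatisation) → THF acetal + δ-lactone (cascade) → D.

Assumption: numbered compounds are skeleton-bearing starting materials, intermediates and the target; other reagents are given by name and SMILES in each step. Atom labels C1–C20 are ent-kaurane positions (C19 = CH2O on C4, C20 = CH2O on C10, C6 = acetal carbon, C7 = lactone C=O, C15 = ketone, C17 = methyl on C16).

**Step 1**
Reactants: 1, methyl 3-oxocyclohex-1-ene-1-carboxylate
Product: 2, methyl (1R)-1-methyl-3-{[(trifluoromethyl)sulfonyl]oxy}cyclohex-2-ene-1-carboxylate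
Conditions: Me3Al, CuTC (5 mol %), chiral phosphoramidite L* (10 mol %), Et2O, −30 °C; then MeLi, PhNTf2, THF, −78 → 0 °C
Reagents that add atoms: trimethylaluminium, C[Al](C)C; N-phenyl-bis(trifluoromethanesulfonimide), FC(F)(F)S(=O)(=O)N(c1ccccc1)S(=O)(=O)C(F)(F)F
Why: Cu-catalysed asymmetric conjugate addition puts methyl on the ester-bearing β-carbon, creating the C4 quaternary centre (R; ligand enantiomer chosen accordingly), and in situ triflation of the regiodefined enolate fixes the alkene at C5=C10.

**Step 2**
Reactants: 2
Product: 3, dimethyl (3R)-3-methylcyclohex-1-ene-1,3-dicarboxylate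
Conditions: Pd(OAc)2, dppp, CO (1 atm), MeOH, Et3N, DMF, 60 °C
Reagents that add atoms: carbon monoxide, [C-]#[O+]; methanol, CO
Why: Pd-catalysed methoxycarbonylation of the vinyl triflate installs C20 without touching the quaternary centre.

**Step 3**
Reactants: 3
Product: 4, [(1R)-3-(hydroxymethyl)-1-methylcyclohex-2-en-1-yl]methanol
Conditions: DIBAL-H (6 equiv), CH2Cl2, −78 → 0 °C
Reagents that add atoms: none
Why: Hydride reduction of both esters (1,2-reduction of the enoate) gives the neopentyl C19–OH and the allylic C20–OH.

**Step 4**
Reactants: 5, 1,4-dibromobenzene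
Product: 6, 4-(trimethylsilyl)benzoic acid
Conditions: n-BuLi, THF, −78 °C; TMSCl; then n-BuLi, −78 °C; CO2; H3O+
Reagents that add atoms: chlorotrimethylsilane, C[Si](C)(C)Cl; carbon dioxide, O=C=O
Why: Two sequential Br/Li exchanges with silylation and then carboxylation are standard aryllithium chemistry.

**Step 5**
Reactants: 6
Product: 7, 4-(trimethylsilyl)cyclohexa-2,5-diene-1-carboxylic acid (Cs-symmetric, cis/trans mixture)
Conditions: Li, NH3(l)/THF, −78 °C; NH4Cl
Reagents that add atoms: none
Why: Birch reduction of a benzoic acid reduces the ipso and para carbons (the para carbanion is also α-silyl-stabilised), giving the symmetric 2,5-diene with a bis-allylic silane at C12.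

**Step 6**
Reactants: 4; 7
Product: 8, [(3R)-3-(hydroxymethyl)-3-methylcyclohex-1-en-1-yl]methyl 4-(trimethylsilyl)cyclohexa-2,5-diene-1-carboxylate
Conditions: PPh3, DIAD, THF, 0 °C
Reagents that add atoms: none (both partners are numbered reactants)
Why: Mitsunobu esterification is selective for the unhindered allylic C20–OH because SN2 at the neopentyl C19 carbinol is blocked, and the neutral conditions spare the allylsilane and the acidic dienyl α-H.

**Step 7**
Reactants: 8
Product: 9, [(3R)-3-{[methoxy(phenylselanyl)methoxy]methyl}-3-methylcyclohex-1-en-1-yl]methyl 4-(trimethylsilyl)cyclohexa-2,5-diene-1-carboxylate (1:1 at the Se,O,O-carbon)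
Conditions: HC(OMe)3, PPTS (cat.), 40 °C (−MeOH); then PhSeSiMe3, TMSOTf (10 mol %), CH2Cl2, −78 °C
Reagents that add atoms: trimethyl orthoformate, COC(OC)OC; (phenylseleno)trimethylsilane, C[Si](C)(C)[Se]c1ccccc1
Why: Orthoester exchange onto C19–OH followed by Lewis-acid O→Se exchange (the reaction used to make selenoglycosides) gives an anomeric-type selenide that is a precursor of the alkoxy(methoxy)methyl radical.

**Step 8 (key step)**
Reactants: 9
Product: 10, tetracyclic lactone acetal: 6-methoxy-6,19-epoxide (cis-fused THF acetal, both C6 epimers), 7,20-olide spiro at C10 and cis-fused (H8 cis to H9) to a cyclohex-13-ene ring C carrying 12-SiMe3 (both C12 epimers); C4, C5, C9 and C10 as in ludongnin I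
Conditions: Bu3SnH (1.3 equiv) and AIBN (0.3 equiv) by syringe pump over 10 h, PhMe, 110 °C, 2 mM
Reagents that add atoms: none
Why: Proposed new method: Se abstraction gives the nucleophilic dialkoxymethyl radical, which closes 5-exo onto C5 of the trisubstituted alkene (cis-fused THF forced by the C19 tether on the α face, so C5 follows C4); the resulting tertiary C10 radical then closes 6-exo through the ester onto one of the two diastereotopic diene alkenes, bonding on the β face of ring A anti to the new THF ring (sets C10) and selecting the alkene that places ring C on the side of the C1 methylene rather than the bulky C5 branch (sets C9, and C8 as the cis ring fusion), and the β-silyl C11 radical is reduced by tin hydride; the closest known reactions are Ueno–Stork and anomeric-radical 5-exo acetal cyclisations and tin-hydride radical desymmetrisations of Birch-derived 1-substituted cyclohexa-2,5-dienes.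

**Step 9**
Reactants: 10
Product: 11, the same tetracycle without silicon, with the ring C alkene at C12=C13 and a single (6S) acetal (OMe cis to H5, trans to C10)
Conditions: TFA (10 equiv), CH2Cl2–MeOH (5:1), 0 °C → rt
Reagents that add atoms: none net (methanol, CO, only exchanges the acetal OMe)
Why: SE2′ protodesilylation of the allylsilane (H+ to C14, loss of Si from C12) moves the alkene regiospecifically to Δ12, and acidic methanol equilibrates the acetal to the exo anomer.

**Step 10**
Reactants: 11; 12, 2,3-dibromopropanoyl chloride
Product: 13, the 8-(2-bromoprop-2-enoyl) derivative of 11 (acyl group cis to H9; lactone and cyclohexene cis-fused)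
Conditions: LDA, THF, −78 °C; 12, −78 °C; then Et3N, 0 °C → rt
Reagents that add atoms: none besides 12
Why: Claisen-type C-acylation of the lactone enolate occurs on the face syn to the pseudo-axial H9 (C10 and C11 both lie on the other face), setting the C8 quaternary centre, and E1cB loss of HBr gives the 2-bromoenone.

**Step 11**
Reactants: 13
Product: 14, 11,12,16,17-tetradehydro-ludongnin I (bicyclo[3.2.1]octene ring C/D with 16-exo-methylene-15-ketone and a C11=C12 alkene)
Conditions: Pd(OAc)2 (10 mol %), PPh3 (20 mol %), Ag2CO3, MeCN, 80 °C
Reagents that add atoms: none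
Why: Intramolecular Mizoroki–Heck reaction: 5-exo syn-carbopalladation of the Δ12 alkene by the acyl-vinyl palladium forms C13–C16 on the face of the axial acyl group (C13 is fixed by the bridge), and syn β-H elimination towards C11 releases the diene.

**Step 12**
Reactants: 14
Product: 15, ludongnin I, (4R,5R,6S,8S,9S,10R,13R,16R)
Conditions: H2 (1–3 atm), 10 % Pd/C, EtOAc, rt
Reagents that add atoms: none
Why: Catalytic hydrogenation saturates C11=C12 and delivers hydrogen to the exocyclic enone from the open exo face (the C14 side), leaving the C16 methyl endo, towards the C11–C12 bridge, as in the target.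

**Compound list**
1 | methyl 3-oxocyclohex-1-ene-1-carboxylate | COC(=O)C1=CC(=O)CCC1 | starting material
2 | methyl (1R)-1-methyl-3-(triflyloxy)cyclohex-2-ene-1-carboxylate | COC(=O)[C@]1(C)CCCC(OS(=O)(=O)C(F)(F)F)=C1 | intermediate
3 | dimethyl (3R)-3-methylcyclohex-1-ene-1,3-dicarboxylate | COC(=O)[C@]1(C)CCCC(C(=O)OC)=C1 | intermediate
4 | [(1R)-3-(hydroxymethyl)-1-methylcyclohex-2-en-1-yl]methanol | OC[C@]1(C)CCCC(CO)=C1 | intermediate
5 | 1,4-dibromobenzene | Brc1ccc(Br)cc1 | starting material
6 | 4-(trimethylsilyl)benzoic acid | C[Si](C)(C)c1ccc(cc1)C(=O)O | intermediate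
7 | 4-(trimethylsilyl)cyclohexa-2,5-diene-1-carboxylic acid (cis/trans) | OC(=O)C1C=CC(C=C1)[Si](C)(C)C | intermediate
8 | Mitsunobu ester of 4 (at C20–OH) with 7 | OC[C@]1(C)CCCC(COC(=O)C2C=CC(C=C2)[Si](C)(C)C)=C1 | intermediate
9 | C19 methoxy(phenylselanyl)methyl ether of 8 | COC([Se]c1ccccc1)OC[C@]2(C)CCCC(COC(=O)C3C=CC(C=C3)[Si](C)(C)C)=C2 | intermediate
10 | cascade product (C6 and C12 epimer mixtures) | COC1OC[C@]2(C)CCC[C@]3(COC(=O)[C@H]4C=CC(C[C@H]43)[Si](C)(C)C)[C@H]12 | intermediate
11 | desilylated Δ12 lactone acetal, single anomer | CO[C@H]1OC[C@]2(C)CCC[C@]3(COC(=O)[C@H]4CC=CC[C@H]43)[C@H]12 | intermediate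
12 | 2,3-dibromopropanoyl chloride | ClC(=O)C(Br)CBr | starting material
13 | 8-(2-bromoacryloyl) lactone | CO[C@H]1OC[C@]2(C)CCC[C@]3(COC(=O)[C@@]4(C(=O)C(Br)=C)CC=CC[C@H]43)[C@H]12 | intermediate
14 | 11,12,16,17-tetradehydro-ludongnin I | CO[C@H]1OC[C@]2(C)CCC[C@]3(COC(=O)[C@@]45C[C@@H](C=C[C@H]43)C(=C)C5=O)[C@H]12 | intermediate
15 | ludongnin I | CO[C@H]1OC[C@]2(C)CCC[C@]3(COC(=O)[C@@]45C[C@@H](CC[C@H]43)[C@@H](C)C5=O)[C@H]12 | target

**Step count**
Total: 12 steps. Longest linear sequence: 10 steps (1, 2, 3, 6, 7, 8, 9, 10, 11, 12).

**Three steps most likely to fail, with fallbacks**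
- **Step 8 (cascade).** The 6-exo closure must pass through the s-cis ester onto an unactivated alkene, the diene has weak bis-allylic C–H bonds, and the choice between the two alkenes is substrate-controlled. Fallback: use the unsilylated Birch diene, make C8 quaternary first, and oxidise the bis-allylic CH2 to the 4,4-disubstituted cyclohexa-2,5-dienone. The second closure then becomes a polarity-matched 6-exo Giese addition, and reductive 1,3-transposition of the remaining enone (tosylhydrazone, catecholborane) gives the same Δ12 alkene.
- **Step 7 (Se,O,O-orthoformate).** The dialkoxycarbenium intermediate could instead be trapped by the nearby C5=C10 alkene (Prins) or by the allylsilane. Fallback: generate the same radical by decarboxylation. O-alkylate C19–OH with methyl bromo(methoxy)acetate, saponify, make the N-hydroxyphthalimide ester and fragment it reductively, so no cationic step is needed.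
- **Step 10 (C8 acylation).** O-acylation or attack on the wrong face would give the wrong product or the trans-fused isomer. Fallback: acylate the dienyl ester enolate of 9 with 3-chloropropanoyl chloride before the cascade, so C8 is already quaternary and its configuration is fixed by the cis ring fusion formed in the cascade. After step 9, I2/pyridine converts the β-chloroketone to the α-iodoenone for the same Heck closure (one step longer).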